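**Strategy.** Ring A of the isochromene-6,8-dione is cut at C5–C6 and C8–C8a. C6–C7–C8 is a 2-decanoyloxy-2-methylmalonyl unit, and C5, C4a and C8a are the γ-, β- and α-carbons of an enal whose formyl carbon is C1 and whose β-alkynyl group holds C4 and C3. One operation joins an enantiopure malonyl chloride methyl ester (C7 preset by enzymatic desymmetrisation) to the enal's silyl dienol ether by γ-acylation and Dieckmann closure, giving non-aromatic ring A with formyl and alkyne in place. Cycloisomerisation of the formyl oxygen onto the alkyne (O2–C3) then closes ring B. No arene and no late oxidation are needed.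

Key step: step 10

Remark (numbering): atom labels C1–C8a and O2 follow isochromene numbering of the target; ring A is the carbocycle, ring B the pyran.

Remark (configuration): C7 of the target is R. The descriptor changes between R and S along the route only because the CIP ranking of the neighbours changes; every SMILES string shows the same spatial arrangement.

Assumption: the esterase is taken to deliver the R half-ester. The sense of hydrolysis of a 2-alkoxy-2-methylmalonate cannot be predicted with certainty and is to be confirmed by correlation before going on; the fallback for step 3 covers the other outcome.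

**Step 1**
Reactants: 1 dimethyl methylmalonate
Product: 2 dimethyl 2-hydroxy-2-methylmalonate
Conditions: NaH, THF, 0 °C; 3-phenyl-2-(phenylsulfonyl)oxaziridine, −78 → 0 °C; AcOH
Reagents that add atoms: 3-phenyl-2-(phenylsulfonyl)oxaziridine, O=S(=O)(N1OC1c1ccccc1)c1ccccc1
Why: The sodium enolate of the malonate should attack the electrophilic oxygen of the N-sulfonyloxaziridine (enolate hydroxylation), and the product is achiral.

**Step 2**
Reactants: 2 dimethyl 2-hydroxy-2-methylmalonate
Product: 3 dimethyl 2-(benzyloxy)-2-methylmalonate
Conditions: NaH, BnBr, n-Bu4NI (cat.), THF/DMF, 0 °C → rt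
Reagents that add atoms: benzyl bromide, BrCc1ccccc1
Why: Williamson etherification of the tertiary alkoxide, which has no β-hydrogen to eliminate, should give a benzyl ether that is inert to the esterase and removable by hydrogenolysis.

**Step 3**
Reactants: 3 dimethyl 2-(benzyloxy)-2-methylmalonate
Product: 4 (R)-2-(benzyloxy)-3-methoxy-2-methyl-3-oxopropanoic acid
Conditions: pig liver esterase, 0.1 M phosphate buffer pH 7.5, DMSO (10% v/v), 25 °C, pH-stat with 1 M NaOH (1.0 equiv); then 1 M HCl to pH 2
Reagents that add atoms: water, O
Why: Enzymatic desymmetrisation of a prochiral 2,2-disubstituted malonate: the esterase should hydrolyse one of the two enantiotopic methyl esters and stop at the anionic half-ester, which sets the quaternary centre (the later C7) under control of the enzyme's active site.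

**Step 4**
Reactants: 4 (R)-2-(benzyloxy)-3-methoxy-2-methyl-3-oxopropanoic acid
Product: 5 (R)-2-hydroxy-3-methoxy-2-methyl-3-oxopropanoic acid
Conditions: H2 (1 atm), Pd/C (10%), EtOAc, rt
Reagents that add atoms: none
Why: Hydrogenolysis of the benzyl ether should free the tertiary alcohol without touching the ester, the acid or the quaternary centre.

**Step 5**
Reactants: 5 (R)-2-hydroxy-3-methoxy-2-methyl-3-oxopropanoic acid; 6 decanoyl chloride
Product: 8 (R)-2-(decanoyloxy)-3-methoxy-2-methyl-3-oxopropanoic acid, via mixed decanoic anhydride 7 (not isolated)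
Conditions: 6 (2.2 equiv), pyridine, DMAP (cat.), CH2Cl2, 0 °C → rt; then THF/H2O, rt
Reagents that add atoms: none
Why: DMAP-catalysed acylation should esterify the hindered tertiary hydroxyl while the carboxylate is held as its mixed anhydride, which aqueous pyridine then opens at the unhindered decanoyl carbonyl, and the quaternary centre cannot epimerise.

**Step 6**
Reactants: 8 (R)-2-(decanoyloxy)-3-methoxy-2-methyl-3-oxopropanoic acid
Product: 9 methyl (S)-3-chloro-2-(decanoyloxy)-2-methyl-3-oxopropanoate
Conditions: (COCl)2, DMF (cat.), CH2Cl2, 0 °C → rt; evaporate, use crude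
Reagents that add atoms: oxalyl chloride, ClC(=O)C(Cl)=O
Why: Chlorination through the chloroiminium salt should give the acid chloride, which has no α-hydrogen and so can neither form a ketene nor racemise.

**Step 7**
Reactants: 10 (E)-3-methylpent-2-en-4-yn-1-ol; 11 1-bromoheptane
Product: 12 (E)-3-methyldodec-2-en-4-yn-1-ol
Conditions: n-BuLi (2.1 equiv), THF/DMPU, −78 → 0 °C; 11, 0 °C → rt; H2O
Reagents that add atoms: none
Why: Alkylation of the alkoxide–acetylide dianion should occur at the acetylide carbon, since the lithium alkoxide is a much poorer nucleophile towards a primary bromide.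

**Step 8**
Reactants: 12 (E)-3-methyldodec-2-en-4-yn-1-ol
Product: 13 (E)-3-methyldodec-2-en-4-ynal
Conditions: MnO2 (activated, excess), CH2Cl2, rt
Reagents that add atoms: none
Why: Allylic oxidation with MnO2 should stop at the enal and leave the alkyne untouched.

**Step 9**
Reactants: 13 (E)-3-methyldodec-2-en-4-ynal
Product: 14 trimethyl{[(1E)-3-methylidenedodec-1-en-4-yn-1-yl]oxy}silane
Conditions: Et3N, TMSOTf, Et2O, 0 °C; pentane, filter, concentrate, use at once
Reagents that add atoms: trimethylsilyl trifluoromethanesulfonate, C[Si](C)(C)OS(=O)(=O)C(F)(F)F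
Why: Soft enolisation (O-silylation, then removal of a γ-proton by the amine) should give the cross-conjugated silyl dienol ether, because the methyl group carries the only γ-hydrogens, and a minor 1Z isomer would converge in step 10.

**Step 10**
Reactants: 9 methyl (S)-3-chloro-2-(decanoyloxy)-2-methyl-3-oxopropanoate; 14 trimethyl{[(1E)-3-methylidenedodec-1-en-4-yn-1-yl]oxy}silane
Product: 16 (1S)-3-formyl-2-hydroxy-1-methyl-4-(non-1-yn-1-yl)-6-oxocyclohexa-2,4-dien-1-yl decanoate, via δ-keto enal 15 (not isolated)
Conditions: ZnCl2 (1.0 equiv, 1 M in Et2O), CH2Cl2, −40 → 0 °C; volatiles removed; Et3N (3 equiv), THF, 0 °C → rt; cold 0.5 M HCl work-up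
Reagents that add atoms: none
Why: Proposed new method: ZnCl2 activates the acid chloride, and the terminal methylene (C5) of the dienol ether attacks it in a vinylogous Mukaiyama acylation that releases Me3SiCl and forms C5–C6 in the δ-keto enal 15. Et3N with the zinc salt then soft-enolises the doubly activated C5 methylene, and the α-carbon (C8a) of the resulting dienolate adds to the methyl ester and expels methoxide (C8–C8a), a Dieckmann condensation that closes ring A in the 6-exo-trig mode (enolate double bond exocyclic) and ends at the stabilised vinylogous-acid anion. The closest known reaction types are the ZnCl2-mediated C-acylation of silyl enol ethers with acid chlorides, the [3+3] cyclisations of 1,3-bis-silyl enol ethers with 1,3-dielectrophiles, and the Dieckmann condensation. No stereocentre is created: C7 is carried from 9 as a quaternary carbon, and the formyl group on C8a keeps C6 and C8 non-equivalent in every tautomer, so enol–keto shifts cannot racemise it. The step needs γ-attack on the acid chloride and not α- or O-attack or attack on an ester. The γ-preference of silyl dienol ethers towards carbonyl electrophiles, the single γ-terminus of 14 and the much higher electrophilicity of the acid chloride should secure this, and closure on the decanoate would need a seven-membered ring.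

**Step 11**
Reactants: 16 (1S)-3-formyl-2-hydroxy-1-methyl-4-(non-1-yn-1-yl)-6-oxocyclohexa-2,4-dien-1-yl decanoate
Product: 17 (7R)-3-heptyl-7-methyl-6,8-dioxo-7,8-dihydro-6H-isochromen-7-yl decanoate
Conditions: CuI (10 mol%), i-Pr2NEt (1.0 equiv), CH2Cl2, rt
Reagents that add atoms: none
Why: The formyl oxygen of the vinylogous-acid anion should add 6-endo-dig to the copper-activated alkyne at C3, the conjugate position of the C6 dienone, and protonation at C4 with the enol-to-ketone shift at C8 gives the pyran, a known coinage-metal cycloisomerisation of alkynyl formyl vinylogous acids that leaves C7 untouched.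

**Compound list**

1 | dimethyl methylmalonate | COC(=O)C(C)C(=O)OC | starting material
2 | dimethyl 2-hydroxy-2-methylmalonate | COC(=O)C(C)(O)C(=O)OC | intermediate
3 | dimethyl 2-(benzyloxy)-2-methylmalonate | COC(=O)C(C)(OCc1ccccc1)C(=O)OC | intermediate
4 | (R)-2-(benzyloxy)-3-methoxy-2-methyl-3-oxopropanoic acid | c1ccccc1CO[C@](C)(C(O)=O)C(=O)OC | intermediate
5 | (R)-2-hydroxy-3-methoxy-2-methyl-3-oxopropanoic acid | O[C@](C)(C(O)=O)C(=O)OC | intermediate
6 | decanoyl chloride | CCCCCCCCCC(Cl)=O | starting material
7 | decanoic (S)-2-(decanoyloxy)-3-methoxy-2-methyl-3-oxopropanoic anhydride (forms in the flask in step 5) | CCCCCCCCCC(=O)O[C@](C)(C(=O)OC(=O)CCCCCCCCC)C(=O)OC | intermediate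
8 | (R)-2-(decanoyloxy)-3-methoxy-2-methyl-3-oxopropanoic acid | CCCCCCCCCC(=O)O[C@](C)(C(O)=O)C(=O)OC | intermediate
9 | methyl (S)-3-chloro-2-(decanoyloxy)-2-methyl-3-oxopropanoate | CCCCCCCCCC(=O)O[C@](C)(C(Cl)=O)C(=O)OC | intermediate
10 | (E)-3-methylpent-2-en-4-yn-1-ol | OC/C=C(\C)C#C | starting material
11 | 1-bromoheptane | CCCCCCCBr | starting material
12 | (E)-3-methyldodec-2-en-4-yn-1-ol | OC/C=C(\C)C#CCCCCCCC | intermediate
13 | (E)-3-methyldodec-2-en-4-ynal | O=C/C=C(\C)C#CCCCCCCC | intermediate
14 | trimethyl{[(1E)-3-methylidenedodec-1-en-4-yn-1-yl]oxy}silane | CCCCCCCC#CC(=C)/C=C/O[Si](C)(C)C | intermediate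
15 | methyl (2R,5Z)-2-(decanoyloxy)-2-methyl-3-oxo-5-(2-oxoethylidene)tetradec-6-ynoate (forms in the flask in step 10; the alkene geometry is lost on enolisation) | CCCCCCCCCC(=O)O[C@](C)(C(=O)C/C(C#CCCCCCCC)=C/C=O)C(=O)OC | intermediate
16 | (1S)-3-formyl-2-hydroxy-1-methyl-4-(non-1-yn-1-yl)-6-oxocyclohexa-2,4-dien-1-yl decanoate | CCCCCCCCCC(=O)O[C@]1(C)C(=O)C=C(C#CCCCCCCC)C(C=O)=C1O | intermediate
17 | (7R)-3-heptyl-7-methyl-6,8-dioxo-7,8-dihydro-6H-isochromen-7-yl decanoate | CCCCCCCCCC(=O)O[C@]1(C)C(=O)C=C2C=C(CCCCCCC)OC=C2C1=O | target

**Step count.** Total: 11 steps. Longest linear sequence: 8 steps (steps 1–6, 10, 11); the enyne branch (steps 7–9) joins at step 10.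

**Steps most likely to fail**

1. Step 10. The dienol ether may be acylated at oxygen or at the α-carbon, the α-acyloxy acid chloride may ionise and lose CO, or the Dieckmann closure may be outrun by intermolecular aldol condensation of the enal. The fallback uses known chemistry, sets out from 11 and returns at 17. Ring A is taken from an arene and dearomatised. 1-Bromoheptane 11 and LiC≡CH·H2NCH2CH2NH2 in DMSO give non-1-yne F1. Sonogashira coupling (Pd(PPh3)2Cl2, CuI, Et3N, DMF) with the known 6-bromo-2,4-dihydroxy-3-methylbenzaldehyde (O=Cc1c(Br)cc(O)c(C)c1O) gives 2,4-dihydroxy-3-methyl-6-(non-1-yn-1-yl)benzaldehyde F2. Copper-mediated enantioselective oxidative dearomatisation ([Cu(CH3CN)4]PF6, the sparteine enantiomer that delivers the 3S carbinol, i-Pr2NEt, DMAP, O2, CH2Cl2, −78 → −10 °C) gives (3S)-2,3-dihydroxy-3-methyl-6-(non-1-yn-1-yl)-4-oxocyclohexa-1,5-diene-1-carbaldehyde F3. Cycloisomerisation with CuI and i-Pr2NEt gives (7R)-3-heptyl-7-hydroxy-7-methyl-6H-isochromene-6,8(7H)-dione F4. Acylation of the tertiary alcohol with decanoyl chloride 6 (Et3N, DMAP, CH2Cl2) gives 17.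

2. Step 3. The esterase may discriminate poorly between the enantiotopic esters or hydrolyse with the opposite sense. The fallback sets out from 3 and returns at 4. Diester 3 is half-saponified with KOH (1.0 equiv) in MeOH/H2O to racemic 2-(benzyloxy)-3-methoxy-2-methyl-3-oxopropanoic acid F5. Fractional crystallisation of its salt with 1-phenylethylamine should give 1-phenylethylammonium (R)-2-(benzyloxy)-3-methoxy-2-methyl-3-oxopropanoate F6; the amine is used as the enantiomer that gives the less soluble salt of the R acid. Acidification with HCl releases 4.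

3. Step 5. Acylation of the hindered, electron-poor tertiary hydroxyl may be slow while the free malonic half-acid scrambles through anhydrides or decarboxylates. The fallback sets out from 2 and returns at 8. The decanoate is installed before the enzymatic step: diester 2 is acylated with 6 (Et3N, DMAP, CH2Cl2) to dimethyl 2-(decanoyloxy)-2-methylmalonate F7. Esterase hydrolysis in buffer with a cosolvent then removes one methyl ester and gives 8 directly; the tertiary decanoate is not expected to be an esterase substrate, and the sense is again to be confirmed.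

**Further compounds**

F1 | step 10 | non-1-yne | CCCCCCCC#C
F2 | step 10 | 2,4-dihydroxy-3-methyl-6-(non-1-yn-1-yl)benzaldehyde | CCCCCCCC#Cc1cc(O)c(C)c(O)c1C=O
F3 | step 10 | (3S)-2,3-dihydroxy-3-methyl-6-(non-1-yn-1-yl)-4-oxocyclohexa-1,5-diene-1-carbaldehyde | O[C@]1(C)C(=O)C=C(C#CCCCCCCC)C(C=O)=C1O
F4 | step 10 | (7R)-3-heptyl-7-hydroxy-7-methyl-6H-isochromene-6,8(7H)-dione | O[C@]1(C)C(=O)C=C2C=C(CCCCCCC)OC=C2C1=O
F5 | step 3 | racemic 2-(benzyloxy)-3-methoxy-2-methyl-3-oxopropanoic acid | COC(=O)C(C)(OCc1ccccc1)C(O)=O
F6 | step 3 | 1-phenylethylammonium (R)-2-(benzyloxy)-3-methoxy-2-methyl-3-oxopropanoate (the SMILES omits the configuration of the amine) | c1ccccc1CO[C@](C)(C([O-])=O)C(=O)OC.CC([NH3+])c1ccccc1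
F7 | step 5 | dimethyl 2-(decanoyloxy)-2-methylmalonate | CCCCCCCCCC(=O)OC(C)(C(=O)OC)C(=O)OC
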